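The data were generated by integration from invented constants; scatter was added.

**Charge in hand.** The flask holds 20 mM each of left-handed and right-handed substrate, 60.0 mM of reagent and 100 µM of precatalyst, and runs to 10 d.

| setting | grey | blue | teal | flask |
|---|---|---|---|---|
| left-handed substrate | 20 mM | 20 mM | 30 mM | 20 mM |
| right-handed substrate | 20 mM | 20 mM | 30 mM | 20 mM |
| reagent | 84 mM | 130 mM | 60 mM | 60.0 mM |
| precatalyst | 100 µM | 100 µM | 100 µM | 100 µM |
| remark | run made earlier | run made earlier | run made earlier |  |
| time |  |  |  | 10 d |

| run | time / d | right-handed substrate / % | left-handed substrate / % |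
|---|---|---|---|
| grey | 0.500 | 47 | 1 |
| grey | 1.04 | 44 | 0 |
| grey | 2.50 | 37 | 0 |
| grey | 6.00 | 24 | 2 |
| blue | 0.500 | 49 | 0 |
| blue | 1.04 | 39 | 4 |
| blue | 2.50 | 27 | 0 |
| blue | 6.00 | 12 | 2 |
| teal | 0.833 | 47 | 2 |
| teal | 2.00 | 48 | 0 |
| teal | 4.00 | 38 | 2 |
| teal | 6.00 | 35 | 0 |

(readings scatter by 2 percentage points)

- catalyst is single-handed; left-handed substrate and right-handed substrate are mirror images of each other, charged as a racemate, each of them at the stated concentration

1. whether the excess of right-handed substrate over left-handed substrate among what is left of the two reaches 80% by 10 d (yes / no)
2. the highest excess of right-handed substrate over left-handed substrate among what is left of the two up to 10 d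

**Gap needed.** Let D be the base-ten logarithm of right-handed over left-handed substrate, the gap in powers of ten. An excess of 80% is a ratio of 9.00, so it asks for D of 0.954.

**On return.** The teal run had the flask's reagent charge, 60 mM, over more substrate. At 2.00 d it read 48% right-handed and 0% left-handed. Even with left-handed substrate set two standard deviations high, D reads 1.08, above the need. So the reckoning here for the flask is yes, carried over from that teal reading, whose pessimistic excess is 84.6%.

**Not to touch.** No more reagent goes in. At 6.00 d the blue run, with 130 mM, held 12% right-handed substrate, less than the 24% of the grey run with 84 mM.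

**The forecast.** It says yes and 99%: “The excess therefore passes 80% within about a day and approaches 100%”. Its top stands above the pessimistic teal excess reckoned here.

**Flask result.** The flask gives yes and a top excess of 100%; 80% comes at 0.225 d with right-handed substrate at 49.1% of the two substrates charged together, so the needed D puts left-handed substrate there at 5.46% of the same charge. In the flask at 0.0858 d, the half-life of left-handed substrate by its own step is 0.063 d, short against the 10 d allowed, and the ratio of the left-handed to the right-handed rate constant, the selectivity factor, is 125, or 2.10 powers of ten.

    reagent + catalyst + right-handed substrate → catalyst + right-handed product (k = 1070 M⁻² h⁻¹)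
    precatalyst → catalyst (k = 0.896 h⁻¹)
    reagent ⇌ dormant form (K = 0.250, k = 0.199 h⁻¹)
    reagent + catalyst + left-handed substrate → catalyst + left-handed product (k = 1.34 × 10⁵ M⁻² h⁻¹)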